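In a one-step world G and D leave E together, and their share stands still from the first moment.

in all of them: Q 0.0255 M
- south-east: E 0.024 M; run made earlier
- east: E 0.037 M; run made earlier
- flask: E 0.017 M; time 2.5 d

- south-east (time / d: G / %, D / %, E / %): 0.250: 16.5, 54.8, 21.7; 0.833: 22.6, 69.1, 5.4; 1.25: 23.8, 70.4, 3.7; 2.00: 22.9, 73.8, 1.7; 3.00: 24.1, 74.5, 2.6
- east (time / d: G / %, D / %, E / %): 0.625: 14.7, 49.7, 32.0; 1.25: 15.5, 49.2, 28.6; 1.67: 16.4, 51.9, 29.8; 2.50: 15.5, 51.3, 30.6; 3.00: 14.9, 49.9, 28.9

(scatter of a reading: 1 percentage point)



- share of G in G plus D at 4.0 min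
- share of G in G plus D at 2.5 d

I read the south-east fall of E to its first reading as one second-order step at nearly equal charges. That gave the lifetime of E at the charged Q, 93.9 min, and this flask has the same Q. It holds E 0.017 M against Q 0.0255 M, so E is the limiting reagent. Since 2.5 d is 38.3 lifetimes, the share should be that of the last south-east reading, 24.4%, and I first committed to that at both times.

The weak link was the early time. 4.0 min is 0.0426 of a lifetime, while the first reading stands at 3.83 lifetimes, and there the three species fall short by 7 percentage points, so something seemed to be held. Suppose G waits in a holding form (an intermediate) that empties by itself in about that lifetime. G then grows as the square of time while D grows with time, and the share comes to the late ratio of G to D, 0.323, times the count over two, 0.689%.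

The forecast said 24% (20% to 28%) at the early time and 24% (22% to 26%) at the late one, finding “no real trend with time”. It differs from my early figure and agrees with my late one.

The flask gave 1.12% and 24.4%.

    E + Q ⇌ L (K = 18.2 M⁻¹, k = 0.348 M⁻¹ min⁻¹)
    E + Q ⇌ J (K = 39.0 M⁻¹, k = 0.443 M⁻¹ min⁻¹)
    E + Q → D (k = 0.460 M⁻¹ min⁻¹)
    J → G (k = 0.00583 min⁻¹)
    Q ⇌ Z (K = 0.360, k = 9.63 × 10⁻⁴ min⁻¹)
    E + J → X (k = 0.0435 M⁻¹ min⁻¹)

G comes from J, whose half-life on that path is 0.083 d, a lifetime about twice mine. At the start the forward paths use E for D and for J at a ratio of 1.0, against the 3.09 of D to G that I read late, and the flask's early share is 1.63 times my 0.689%.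

A form that empties by itself has a lifetime with no Q in it, so the neighbour with 0.10 M of Q should keep this flask's early share, 1.12%. It computed 1.18%.

All runs were computed from invented constants; noise was put on by code.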